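# Proposed total synthesis of CNP0149338.1

## Structural features

Kaurane-type numbering is used. Ring A is C1–C5/C10, ring B is C5–C10, ring C is C8, C9, C11–C14, and ring D is C11, C12, C13, C16, C15. C17 is the exocyclic methylene, C18/C19 are the methyls on C4, C20 is the methyl on C10, and "α" is the face that carries C20.

1. The target is a trans-decalin (A/B) joined through the tetrasubstituted C8=C9 double bond to a bicyclo[3.2.1]octene (C/D). The bridgeheads are C11 and C13, C12 is the one-carbon bridge, C15–C16 is the two-carbon bridge on the β face, and C9=C8–C14 is the three-carbon bridge.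
2. The acyl carbon C15 sits on C11 and not on C8 as in an ent-kaurane. C15(=O)–C11–C9=C8 is therefore a β,γ-unsaturated ketone whose α-carbon is a bridgehead.
3. There are two blocks of adjacent stereocentres, C1/C10/C5/C6 and C11/C12/C13. They are separated by the flat C8=C9 unit, so their relative configuration has to be relayed across it.
4. The 1-OAc (equatorial) and 6-OH (axial) groups are cis to C20, H5 is β, and the 12-OH points toward the C15–C16 bridge.
5. The fragile groups are the α-methylene ketone (Michael acceptor), the β-hydroxy ketone C12–C11–C15 (retro-aldol), the acetate, and the hindered axial 6-OH.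
6. The real difficulty is the C11–C15 bond next to a tetrasubstituted alkene that is itself flanked by quaternary C10, together with the bridged C/D unit of correct configuration relative to C10.
7. The key step exploits the array C15–C11–C9=C8–(H8). Read backwards, it is the retron of a carbonyl–alkene (Prins/ene-type) addition to a C9=C11 double bond with migration of that bond into C8=C9.

## Logic of the disconnections

**24 ⇒ 23 ⇒ 22.** The two O–Si bonds and the C16=C17 bond are cut. The Michael acceptor and the free β-hydroxy ketone are the most fragile parts, so they appear last. C16 is the only enolisable position of 22, because C11 is a bridgehead. The forward steps therefore need only a mild methylenation and an acidic desilylation.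

**22 ⇒ 21 ⇒ 20 (key).** The C11–C15 bond is cut, the double bond goes back from C8=C9 to C9=C11, and a hydrogen returns to C8. This removes ring D, the seven-membered ring, the bridge, the tetrasubstituted alkene and the C11 stereocentre in one operation, and leaves an unbridged tricycle. The forward step needs attack through C11 only, from the β face only, and loss of H8 only.

**20 ⇒ 18.** The C15–C16 bond is cut (one-carbon homologation). This turns the side chain into a formyl group, which is the activating group of a dienophile. The forward step must not epimerise C13.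

**18 ⇒ 16 + 17.** The C12–C13 and C8–C14 bonds are cut (Diels–Alder). Ring C and the stereocentres C8, C12 and C13 are removed as a group. The forward step needs "ortho" regiochemistry, endo topology and attack on the β face.

**16 ⇒ 15 ⇒ 14 ⇒ 12 ⇒ 11.** The C11–C12 bond is cut (one-carbon homologation), and C5/C6 are returned to a silyl enol ether. The enol ether of 11 stores the C6 oxygen until the aldehyde has been masked. The forward steps need protonation at C5 and hydride delivery at C6, both from the β face.

**11 ⇒ 9 + 10.** The C9–C10 and C7–C8 bonds are cut (Diels–Alder). Ring B and quaternary C10 are removed, which leaves a monocyclic diene and a three-carbon ynal. The forward step needs addition anti to the C1 acetoxy group.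

**9 ⇒ 8 ⇒ 7 ⇒ 6.** The functional groups are reverted and the C1–H bond is cut (asymmetric ketone reduction). C1 becomes the only stereocentre that has to come from a catalyst. The forward step must reduce one of two ketones.

**6 ⇒ 3 + 4, and 3 ⇒ 1.** The C5–C6 bond and the two C4–CH3 bonds are cut (vinylogous-ester chemistry), which ends at commercial materials.

## Other disconnections considered

**Alternative 1:** This is the cut that comes to mind first. C11–C15 is cut and C8–C15 is made, so the forward key step is a photochemical 1,3-acyl shift of the ent-kaur-9(11)-en-15-one isomer A1. A1 has the same number of rings and stereocentres as the target, plus a quaternary bridgehead C8, so nothing is simplified and the bridged system still has to be built. The shift connects two β,γ-enones and can at best reach a photostationary mixture. The cross-conjugated methylene ketone also absorbs in the same region. The chosen plan reaches the C11–C15 connectivity directly from an unbridged tricycle.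

**Alternative 2:** C11–C15 and C13–C16 are cut together. The forward key step is a dearomatising arene–alkene meta photocycloaddition across C11/C13 of the 12-methoxy arene A2, followed by protonolysis of the methoxycyclopropane to the C12 ketone, C14H2 and C8=C9.

- The atom mapping is perfect, but the addition has to be intermolecular. A tether from O1 cannot reach C15, because the C11–C15 bond leans away from C10.
- C11 is crowded by the peri C1 substituent, and the two faces differ little at C11–C13.
- An unsymmetrical alkene would orient by sterics toward the wrong regioisomer, while a symmetrical one postpones the C15/C16 differentiation.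
- A2 also needs a C9–C10 bond made meta to the methoxy group, so the route would be longer than the chosen one.

**Alternative 3:** C9–C10 and C7–C8 are cut with rings C/D intact. The forward key step is a Diels–Alder reaction of diene 9 with a transient bicyclo[3.2.1]oct-2-yne released by fluoride from silyl triflate A3.

- The union is convergent and fixes the relative configuration by the choice of enantiomers.
- However, the fully substituted diene terminus C10 has to bond to the alkyne carbon next to bridgehead C11. Sterics favour the opposite orientation, and only a weak inductive distortion opposes it.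
- [2+2] addition to the enol ether can compete.
- A3 itself, with C12–O, a differentiated ring D, a regiodefined triflate and a single enantiomer, would cost about as many steps as the whole chosen route.

Key step: step 13

Route in one sentence: ring D and the bridge are closed by a Lewis-acid Prins cyclisation of the unbridged Δ9(11) tricyclic aldehyde 20, in which C11 attacks C15 and loss of H8 moves the double bond into C8=C9.

Remark on the chemistry: the enol-ether geometries of 12 and 19 and the C15 carbinol configuration of 21 are left open, because each is erased in the following operation.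

## Steps

Step 1
Reactants: 1 3-ethoxy-2-methylcyclohex-2-en-1-one
Product: 3 3-ethoxy-2,6,6-trimethylcyclohex-2-en-1-one, via monomethyl enone 2 (not isolated)
Conditions: LDA, THF, −78 °C, then MeI; second portion of LDA, then MeI, −78 to 0 °C
Reagents that add atoms: iodomethane, CI
Why: Stork–Danheiser kinetic α′-alkylation; the vinylogous ester can be deprotonated only at C6, so two rounds should place the geminal methyl groups (future C18/C19) next to the ketone.

Step 2
Reactants: 3 3-ethoxy-2,6,6-trimethylcyclohex-2-en-1-one; 4 ethyl vinyl ether
Product: 6 3-acetyl-2,4,4-trimethylcyclohex-2-en-1-one, via tertiary carbinol 5 (not isolated)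
Conditions: 4, t-BuLi, THF, −78 to 0 °C; add 3, −78 °C; then 1 M HCl, THF, 0 °C
Reagents that add atoms: water, O
Why: 1,2-addition of the small acyl-anion equivalent 1-ethoxyvinyllithium to the hindered ketone, then Stork–Danheiser transposition; acid ionises the tertiary allylic alcohol and hydrolyses both enol ethers, which puts the ring carbonyl at future C1 and the acetyl group (C6, C7) on C5.

Step 3
Reactants: 6 3-acetyl-2,4,4-trimethylcyclohex-2-en-1-one
Product: 7 (S)-3-acetyl-2,4,4-trimethylcyclohex-2-en-1-ol
Conditions: (R)-Me-CBS (cat.), BH3·SMe2, THF, −30 °C; MeOH quench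
Reagents that add atoms: none
Why: Corey–Bakshi–Shibata reduction; 2-methylcyclohexenones are good substrates (the alkene side acts as the large group, so the (R)-catalyst should give the S carbinol, future C1). The acetyl carbonyl is flanked by the C4 methyls and the C10 methyl, is twisted out of conjugation like a mesityl ketone, and should stay untouched.

Step 4
Reactants: 7 (S)-3-acetyl-2,4,4-trimethylcyclohex-2-en-1-ol
Product: 8 (S)-3-acetyl-2,4,4-trimethylcyclohex-2-en-1-yl acetate
Conditions: Ac2O, pyridine, DMAP (cat.), CH2Cl2, 0 °C
Reagents that add atoms: acetic anhydride, CC(=O)OC(C)=O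
Why: standard acylation; the acetate of the target is installed here, and all later reagents are chosen to tolerate it, so no protecting-group exchange at O1 is needed.

Step 5
Reactants: 8 (S)-3-acetyl-2,4,4-trimethylcyclohex-2-en-1-yl acetate
Product: 9 (S)-3-[1-(tert-butyldimethylsilyloxy)ethenyl]-2,4,4-trimethylcyclohex-2-en-1-yl acetate
Conditions: TBSOTf, Et3N, CH2Cl2, 0 °C
Reagents that add atoms: tert-butyldimethylsilyl triflate, CC(C)(C)[Si](C)(C)OS(=O)(=O)C(F)(F)F
Why: soft enolisation; the methyl group is the only enolisable position of the ketone and the acetate is much less acidic, so the 2-silyloxydiene C7=C6(OTBS)–C5=C10 should form cleanly.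

Step 6
Reactants: 9 (S)-3-[1-(tert-butyldimethylsilyloxy)ethenyl]-2,4,4-trimethylcyclohex-2-en-1-yl acetate; 10 propynal
Product: 11 AB dienal (1α-OAc; C10 quaternary with C20 α; C5=C6-OTBS; C7H2; C8H=C9-C11HO)
Conditions: toluene, BHT, 60–80 °C, sealed tube
Reagents that add atoms: none
Why: Diels–Alder reaction of a vinylcyclohexene-type diene with an ynal; the 2-silyloxy group ("para" rule) and the disubstituted terminus C10 ("ortho" rule) both direct C7 to the alkyne CH (C8) and C10 to the formyl-bearing carbon (C9). A(1,2) strain with the C10 methyl makes the C1 acetoxy group pseudo-axial, so the ynal should add to the opposite (β) face, which places C20 cis to OAc.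

Step 7
Reactants: 11 AB dienal
Product: 12 AB methyl dienol ether (as 11 with C11H=C12H-OMe in place of CHO; E/Z mixture)
Conditions: MeOCH2PPh3Cl, KHMDS, THF, −78 to 0 °C
Reagents that add atoms: (methoxymethyl)triphenylphosphonium chloride, COC[P+](c1ccccc1)(c1ccccc1)c1ccccc1.[Cl-]
Why: Wittig methoxymethylenation adds C12 and masks the aldehyde; the aldehyde reacts far faster than the acetate, and the silyl enol ether is inert to the ylide.

Step 8
Reactants: 12 AB methyl dienol ether
Product: 14 6α-alcohol (5β-H trans-decalin; axial 6α-OH; C8H=C9-C11H=C12H-OMe; 1α-OAc), via 6-ketone 13 (not isolated)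
Conditions: TBAF/AcOH (1:1), THF, 0 °C; then NaBH4, MeOH, −20 °C
Reagents that add atoms: none
Why: buffered fluoride cleaves only the silyl enol ether. C5 is protonated and C6 then receives hydride from the β face, because the α face carries the axial C20 and C19 methyls. This should give the trans ring fusion and the axial alcohol, as in hydride reductions of 6-oxo trans-decalins with an angular methyl group.

Step 9
Reactants: 14 6α-alcohol
Product: 15 hydroxy enal (exocyclic C9=C11H-C12HO with C12 cis to C8; C8H2; 6α-OH; 1α-OAc)
Conditions: oxalic acid, THF/H2O, 0 °C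
Reagents that add atoms: water, O
Why: mild enol-ether hydrolysis; protonation at the vinylogous position C8 leads to the conjugated enal. Any β,γ-isomer is harmless, because both give the same dienol ether in step 10.

Step 10
Reactants: 15 hydroxy enal
Product: 16 bis-silyl diene (6α-OTBS; C8H=C9-C11H=C12H-OTBS with 11E geometry; 1α-OAc)
Conditions: TBSOTf (excess), Et3N, CH2Cl2, −78 to 0 °C
Reagents that add atoms: tert-butyldimethylsilyl triflate, CC(C)(C)[Si](C)(C)OS(=O)(=O)C(F)(F)F
Why: one operation silylates the hindered 6-OH and converts the enal into the 1-silyloxydiene by O-silylation and γ-deprotonation. C8 carries the only γ-hydrogens, and the s-trans enal should give the E enol ether.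

Step 11
Reactants: 16 bis-silyl diene; 17 acrolein
Product: 18 ABC aldehyde (8α-H; C9=C11; 12β-OTBS; 13β-CHO as C16; 13α-H; 6α-OTBS; 1α-OAc)
Conditions: toluene, BHT, 25–50 °C
Reagents that add atoms: none
Why: Diels–Alder reaction of a 1-silyloxydiene; the oxygen donor enforces "ortho" regiochemistry (C12–C13 and C8–C14), and the endo rule with the E diene gives the 12,13-cis product. The α face is blocked by the axial C20 methyl and the axial 6α-OTBS group, so acrolein should add from the β face, which sets C8, C12 and C13 relative to C10.

Step 12
Reactants: 18 ABC aldehyde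
Product: 20 homologated aldehyde (as 18 with 13β-CH2CHO; C16H2-C15HO), via methyl enol ether 19 (not isolated)
Conditions: MeOCH2PPh3Cl, KHMDS, THF, −78 °C; then TsOH·H2O (cat.), acetone/H2O, 0 °C
Reagents that add atoms: (methoxymethyl)triphenylphosphonium chloride, COC[P+](c1ccccc1)(c1ccccc1)c1ccccc1.[Cl-]; water, O
Why: Wittig methoxymethylenation and enol-ether hydrolysis add C15; a pre-formed ylide at low temperature is used to keep C13 from epimerising, and the brief mild acid should spare the TBS ethers.

Step 13
Reactants: 20 homologated aldehyde
Product: 21 tetracyclic 15-ol (C8=C9; C11-H α; C15H-OH with open configuration; C16H2; 12-OTBS syn to C15-C16; 6α-OTBS; 1α-OAc)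
Conditions: Me2AlCl (excess), CH2Cl2, −78 to −30 °C; aq. Rochelle salt
Reagents that add atoms: none
Why: Me2AlCl binds the aldehyde of 20, and the C9=C11 double bond attacks C15 through its less substituted carbon C11, which places the charge on tertiary C9; loss of H8 then gives the tetrasubstituted C8=C9 bond and the aluminium alkoxide of 21 (Prins cyclisation, the stepwise form of a carbonyl–ene reaction; the closest known type is the Me2AlCl-promoted cyclisation of unsaturated aldehydes). Ring D (C11, C12, C13, C16, C15) closes in a 5-exo-trig mode with respect to the alkene, and the same bond closes the seven-membered ring C8–C9–C11–C15–C16–C13–C14, that is, the bicyclo[3.2.1]octene. C11 is controlled by the tether: the 2-oxoethyl arm stands on the β face of C13 (in step 11 it was the endo group lying under the new alkene), so C15 can reach only the β face of C11. C15 is not controlled and is erased in step 14. Attack through C11 rather than C9 (which would give a bicyclo[2.2.2]octane) follows from a tertiary versus a secondary cation, and from the quaternary centre that attack through C9 would create next to C10. The position of the new double bond is secured by the substrate: C10 has no hydrogen and C11 becomes a bridgehead, so H8 is the only proton that can leave; because H8 is α and the carbonyl arrives from β, the transfer cannot be concerted, which is why a stepwise course is assumed. Me2AlCl is chosen because its methyl groups destroy adventitious acid, so the trisubstituted alkene is not isomerised before the C–C bond forms and the allylic C12 silyl ether is not ionised.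

Step 14
Reactants: 21 tetracyclic 15-ol
Product: 22 15-ketone (C15=O; C16H2; otherwise as 21)
Conditions: Dess–Martin periodinane, NaHCO3, CH2Cl2, 0 °C
Reagents that add atoms: none
Why: neutral Dess–Martin oxidation of the only free alcohol; the β,γ-double bond cannot move into conjugation, because C11 is a bridgehead.

Step 15
Reactants: 22 15-ketone
Product: 23 bis-TBS ether of the target (C16=C17H2)
Conditions: (CH2O)n, i-Pr2NH·TFA, THF, reflux
Reagents that add atoms: formaldehyde (as paraformaldehyde), C=O
Why: Mannich-type α-methylenation under buffered conditions; C16 is the only enolisable position, β-elimination of the 12-silyloxy group is forbidden by the bridgehead, and the acetate is not exposed to strong base.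

Step 16
Reactants: 23 bis-TBS ether of the target
Product: 24 CNP0149338.1 (target)
Conditions: HF·pyridine, THF, 0 °C to rt (aq. HF/MeCN for the hindered 6-OTBS if needed)
Reagents that add atoms: none
Why: acidic fluoride desilylation avoids the basic media that would trigger retro-aldol cleavage or conjugate addition, and the acetate should survive.

## Compound list

1 | 3-ethoxy-2-methylcyclohex-2-en-1-one | CCOC1=C(C)C(=O)CCC1 | starting material
2 | 3-ethoxy-2,6-dimethylcyclohex-2-en-1-one (racemic) | CCOC1=C(C)C(=O)C(C)CC1 | intermediate
3 | 3-ethoxy-2,6,6-trimethylcyclohex-2-en-1-one | CCOC1=C(C)C(=O)C(C)(C)CC1 | intermediate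
4 | ethyl vinyl ether | C=COCC | starting material
5 | 3-ethoxy-1-(1-ethoxyethenyl)-2,6,6-trimethylcyclohex-2-en-1-ol (racemic) | CCOC1=C(C)C(O)(C(=C)OCC)C(C)(C)CC1 | intermediate
6 | 3-acetyl-2,4,4-trimethylcyclohex-2-en-1-one | CC(=O)C1=C(C)C(=O)CCC1(C)C | intermediate
7 | (S)-3-acetyl-2,4,4-trimethylcyclohex-2-en-1-ol | O[C@H]1CCC(C)(C)C(C(C)=O)=C1C | intermediate
8 | (S)-3-acetyl-2,4,4-trimethylcyclohex-2-en-1-yl acetate | CC(=O)O[C@H]1CCC(C)(C)C(C(C)=O)=C1C | intermediate
9 | (S)-3-[1-(tert-butyldimethylsilyloxy)ethenyl]-2,4,4-trimethylcyclohex-2-en-1-yl acetate | CC(=O)O[C@H]1CCC(C)(C)C(C(=C)O[Si](C)(C)C(C)(C)C)=C1C | intermediate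
10 | propynal | C#CC=O | starting material
11 | AB dienal | O=CC1=CCC(O[Si](C)(C)C(C)(C)C)=C2C(C)(C)CC[C@H](OC(C)=O)[C@@]12C | intermediate
12 | AB methyl dienol ether (E/Z) | COC=CC1=CCC(O[Si](C)(C)C(C)(C)C)=C2C(C)(C)CC[C@H](OC(C)=O)[C@@]12C | intermediate
13 | 6-ketone (5β-H) | COC=CC1=CCC(=O)[C@@H]2C(C)(C)CC[C@H](OC(C)=O)[C@@]12C | intermediate
14 | 6α-alcohol | COC=CC1=CC[C@H](O)[C@@H]2C(C)(C)CC[C@H](OC(C)=O)[C@@]12C | intermediate
15 | hydroxy enal | O=C/C=C1\CC[C@H](O)[C@@H]2C(C)(C)CC[C@H](OC(C)=O)[C@@]12C | intermediate
16 | bis-silyl diene | CC(C)(C)[Si](C)(C)O/C=C/C1=CC[C@H](O[Si](C)(C)C(C)(C)C)[C@@H]2C(C)(C)CC[C@H](OC(C)=O)[C@@]12C | intermediate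
17 | acrolein | C=CC=O | starting material
18 | ABC aldehyde | O=C[C@H]1C[C@H]2C[C@H](O[Si](C)(C)C(C)(C)C)[C@@H]3C(C)(C)CC[C@H](OC(C)=O)[C@@]3(C)C2=C[C@H]1O[Si](C)(C)C(C)(C)C | intermediate
19 | side-chain methyl enol ether (E/Z) | COC=C[C@H]1C[C@H]2C[C@H](O[Si](C)(C)C(C)(C)C)[C@@H]3C(C)(C)CC[C@H](OC(C)=O)[C@@]3(C)C2=C[C@H]1O[Si](C)(C)C(C)(C)C | intermediate
20 | homologated aldehyde | O=CC[C@H]1C[C@H]2C[C@H](O[Si](C)(C)C(C)(C)C)[C@@H]3C(C)(C)CC[C@H](OC(C)=O)[C@@]3(C)C2=C[C@H]1O[Si](C)(C)C(C)(C)C | intermediate
21 | tetracyclic 15-ol (C15 open) | C1C(O)[C@@H]2C3=C(C[C@H]1[C@@H]2O[Si](C)(C)C(C)(C)C)C[C@H](O[Si](C)(C)C(C)(C)C)[C@@H]1C(C)(C)CC[C@H](OC(C)=O)[C@@]31C | intermediate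
22 | 15-ketone | C1C(=O)[C@@H]2C3=C(C[C@H]1[C@@H]2O[Si](C)(C)C(C)(C)C)C[C@H](O[Si](C)(C)C(C)(C)C)[C@@H]1C(C)(C)CC[C@H](OC(C)=O)[C@@]31C | intermediate
23 | bis-TBS ether of the target | C=C1C(=O)[C@@H]2C3=C(C[C@H]1[C@@H]2O[Si](C)(C)C(C)(C)C)C[C@H](O[Si](C)(C)C(C)(C)C)[C@@H]1C(C)(C)CC[C@H](OC(C)=O)[C@@]31C | intermediate
24 | CNP0149338.1 | C=C1C(=O)[C@@H]2C3=C(C[C@H]1[C@@H]2O)C[C@H](O)[C@@H]1C(C)(C)CC[C@H](OC(C)=O)[C@@]31C | target

## Step count and least certain steps

Total step count: 16. Longest linear sequence: 16 (1 to 24).

**Step 13 (key step).**
- What may go wrong: the C9 cation may be diverted before H8 is lost, by a 1,2-shift of C20 from C10 or by capture of chloride. The Lewis acid may ionise the allylic C12 silyl ether. The arm on C13 may also fail to adopt the axial position that cyclisation needs.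
- Fallback, from 20 back to 22, by a concerted dipolar cycloaddition instead of a cation: condensation with hydroxylamine would give oxime F1. Aqueous NaOCl would give nitrile oxide F2, which should add across C9=C11 from the β face (C15 to C11, O to the more substituted C9) to give isoxazoline F3. Reductive N–O cleavage with Mo(CO)6 in wet acetonitrile, followed by imine hydrolysis, would give 9β-hydroxy ketone F4. Dehydration with SOCl2/pyridine can only proceed anti toward the α-H8, and this returns to 22.

**Step 6.**
- What may go wrong: the diene has to become planar against the C4 methyls and the C10 methyl, so cycloaddition may be slower than polymerisation of the ynal. Some addition syn to the acetate would erode the C10 configuration.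
- Fallback, from 9 back to 11, by cycloaddition/elimination with an olefinic acetylene equivalent: 2-chloroacrolein is more reactive and can be activated at low temperature by a mild Lewis acid. It would give chloro aldehyde F5 with the same regiochemistry. DBU would then remove HCl across C8–C9 and return to 11.

**Step 3.**
- What may go wrong: borane may also reduce the acetyl group, or selectivity between the two carbonyls may be too low for a clean mono-reduction.
- Fallback, from 3 back to 8, with the second carbonyl masked as an alkyne: ethynylmagnesium bromide followed by acid would give enynone F6. CBS reduction of its single ketone would give enynol F7. Acetylation would give enynyl acetate F8, and gold(I)-catalysed Markovnikov hydration of the terminal alkyne returns to 8.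

**Step 11.**
- What may go wrong: endo/exo selectivity may be poor (loss of the 12,13-cis relation), or discrimination between the two diene faces may be incomplete.
- Fallback, from 16 back to 18, by stepwise ring closure: a vinylogous Mukaiyama–Michael addition of C8 to acrolein would give dialdehyde F9. An amine-catalysed intramolecular aldol reaction (enamine of the saturated aldehyde onto C12) would give hydroxy aldehyde F10, and silylation with TBSOTf returns to 18.

**Step 12.**
- What may go wrong: the basic ylide may epimerise C13 to the more stable trans isomer, or start β-elimination of the 12-silyloxy group. The acid hydrolysis may cleave the allylic silyl ether.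
- Fallback, from 18 back to 20, without base or acid: Takai–Lombardo methylenation (Zn, CH2Br2, TiCl4) would give vinyl compound F11. Hydroboration of the monosubstituted alkene with 9-BBN, followed by NaBO3, would give primary alcohol F12, and Dess–Martin oxidation returns to 20.

## Further compounds

F1 | step 13 | oxime of 20 | ON=CC[C@H]1C[C@H]2C[C@H](O[Si](C)(C)C(C)(C)C)[C@@H]3C(C)(C)CC[C@H](OC(C)=O)[C@@]3(C)C2=C[C@H]1O[Si](C)(C)C(C)(C)C
F2 | step 13 | nitrile oxide | [O-][N+]#CC[C@H]1C[C@H]2C[C@H](O[Si](C)(C)C(C)(C)C)[C@@H]3C(C)(C)CC[C@H](OC(C)=O)[C@@]3(C)C2=C[C@H]1O[Si](C)(C)C(C)(C)C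
F3 | step 13 | isoxazoline (C15=N–O–C9, O on the β face) | C1C2=NO[C@@]35[C@@H]2[C@@H](O[Si](C)(C)C(C)(C)C)[C@@H]1C[C@H]3C[C@H](O[Si](C)(C)C(C)(C)C)[C@@H]4C(C)(C)CC[C@H](OC(C)=O)[C@@]54C
F4 | step 13 | 9β-hydroxy 15-ketone | C1C(=O)[C@@H]2[C@]3(O)[C@@H](C[C@H]1[C@@H]2O[Si](C)(C)C(C)(C)C)C[C@H](O[Si](C)(C)C(C)(C)C)[C@@H]4C(C)(C)CC[C@H](OC(C)=O)[C@@]34C
F5 | step 6 | 9-chloro aldehyde (C9 open) | O=CC1(Cl)CCC(O[Si](C)(C)C(C)(C)C)=C2C(C)(C)CC[C@H](OC(C)=O)[C@@]12C
F6 | step 3 | 3-ethynyl-2,4,4-trimethylcyclohex-2-en-1-one | C#CC1=C(C)C(=O)CCC1(C)C
F7 | step 3 | (S)-3-ethynyl-2,4,4-trimethylcyclohex-2-en-1-ol | O[C@H]1CCC(C)(C)C(C#C)=C1C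
F8 | step 3 | (S)-3-ethynyl-2,4,4-trimethylcyclohex-2-en-1-yl acetate | CC(=O)O[C@H]1CCC(C)(C)C(C#C)=C1C
F9 | step 11 | dialdehyde (8α-H; C8–C14H2–C13H2–C16HO; exocyclic enal) | O=CCC[C@H]1C[C@H](O[Si](C)(C)C(C)(C)C)[C@@H]2C(C)(C)CC[C@H](OC(C)=O)[C@@]2(C)C1=CC=O
F10 | step 11 | 12β-hydroxy aldehyde | O=C[C@H]1C[C@H]2C[C@H](O[Si](C)(C)C(C)(C)C)[C@@H]3C(C)(C)CC[C@H](OC(C)=O)[C@@]3(C)C2=C[C@H]1O
F11 | step 12 | 13β-vinyl compound | C=C[C@H]1C[C@H]2C[C@H](O[Si](C)(C)C(C)(C)C)[C@@H]3C(C)(C)CC[C@H](OC(C)=O)[C@@]3(C)C2=C[C@H]1O[Si](C)(C)C(C)(C)C
F12 | step 12 | 13β-(2-hydroxyethyl) compound | OCC[C@H]1C[C@H]2C[C@H](O[Si](C)(C)C(C)(C)C)[C@@H]3C(C)(C)CC[C@H](OC(C)=O)[C@@]3(C)C2=C[C@H]1O[Si](C)(C)C(C)(C)C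
A1 | alternative 1 | ent-kaur-9(11),16-dien-15-one isomer of the target | C=C1C(=O)[C@@]23C[C@H](O)[C@@H]4C(C)(C)CC[C@H](OC(C)=O)[C@@]4(C)C2=C[C@@H](O)[C@@H]1C3
A2 | alternative 2 | 1α-acetoxy-6α-hydroxy-12-methoxy-ent-podocarpa-8,11,13-triene | COc1ccc2C[C@H](O)[C@@H]3C(C)(C)CC[C@H](OC(C)=O)[C@@]3(C)c2c1
A3 | alternative 3 | C/D silyl triflate (C9–OTf, C8–SiEt3, C15 dioxolane, 12-OTBS) | C1C2(OCCO2)[C@@H]3C(OS(=O)(=O)C(F)(F)F)=C([Si](CC)(CC)CC)C[C@H]1[C@@H]3O[Si](C)(C)C(C)(C)C
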